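## Structural features

The target is a 2,3-dihydro-1-benzofuran (O1, C2, C3, C3a, C7a fused to a benzo ring) that carries a 4-hydroxyphenyl ring on C2, a 2,4-dihydroxybenzoyl ketone on C3 and, on C5 (para to O1), an (E)-3-(2,4-dihydroxyphenyl)-3-oxoprop-1-enyl chain, that is, a 2'-hydroxychalcone. C2 and C3 are the only stereocentres; they are adjacent, both S, and their substituents are trans. C3–H is benzylic and alpha to a ketone, so it epimerises easily and its enolate can expel O1 by beta-elimination. C2–O1 is a para-hydroxybenzylic aryl ether that can ionise to a quinone methide under acid or base, the 2'-hydroxychalcone can close to a flavanone, and the five phenols are easily oxidised. The real difficulty is absolute and relative control of C2/C3 on a ring whose C3 bears both the aromatic carbon C3a and an exocyclic carbonyl carbon; the enone and the aryl ketone are routine. The key step exploits exactly this pattern (O1 and an aryl group on C2, C3a and a carbonyl carbon on C3): it is what remains when, in a 2-arylchroman-4-one, the benzo carbon C4a migrates from the carbonyl carbon C4 to C3, so that the five-membered ring is a ring-contracted flavanone with the old C4 extruded as the exocyclic carbonyl carbon. In one sentence, the route is the oxidative ring contraction of an enantioenriched 6-bromoflavanone by trivalent iodine, a description that does not fit an oxidative chalcone dimerisation or a carbene C–H insertion.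

## Logic of the disconnections

**19 to 18.** The five phenolic O–H bonds are traced back to O–Si bonds. The cut is made there because a free 2-hydroxyl would add to the vinyl ketone of 17 and free phenols would not survive the organometallic steps. The gain is a single final unmasking. The demand is a near-neutral desilylation that does not open C2–O1 or close the chalcone.

**18 to 14 and 17.** The bond between C5 of the benzofuran and the beta carbon of the enone is cut. This turns the chalcone into an aryl bromide and a vinyl ketone, and the bromide is inert in every earlier step. It also avoids a hydroxide-mediated aldol condensation on a base-sensitive ketone. The demand is a Heck coupling that runs at low temperature with a hindered amine in the presence of the acidic C3–H.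

**14 to 9 and 12; 17 to 16 to 12 and 15; 12 to 11 to 10.** In both ketones the bond between the carbonyl carbon and the resorcinol ring carbon is cut. One nucleophile, 12, then serves twice, so both resorcinol rings come from 10; 12 is prepared once from 11 as a stock solution and divided between the two additions. The demand is that acyl substitution on 9 stops at the ketone stage (held as 13 until work-up), that 12 adds 1,2 to 15, and that 12 is stable enough in solution to be portioned.

**9 to 8 to 7.** This is functional group interchange only: the amide returns to the methyl ester and the silyl ether on the C2 aryl ring returns to an acetate. The acetate is wanted in the key step as a weakly donating group and is removed by the same reagent that makes the amide. The demand is that one aluminium amide reagent cleaves both esters without enolising C3.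

**7 to 3 (key).** Read backwards, the C3–C3a bond is cut and C3a is reconnected to the ester carbon. The five-membered ring re-expands to the six-membered ring of 3, and the ester carbon becomes the ketone carbon C4. The gain is large: a heterocycle with two adjacent stereocentres becomes a flavanone with one. The demand on the forward step is that the ring bond C4–C4a migrates in preference to anything else, and stereospecifically, so that C2 dictates C3.

**3 to 1 and 2.** The C2–aryl bond is cut, leaving two commercial compounds. The demand is an enantioface-selective 1,4-arylation of 1 that tolerates the aryl bromide and the acetate.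

## Other disconnections considered

Alternative 1: This is the first disconnection that comes to mind, since the target is formally a dimer of isoliquiritigenin A1.
- Cut: C3–C3a and C2–O1.
- Forward key step: one-electron oxidation of A1 (Ag2O, or a peroxidase with H2O2). The phenoxyl radical, delocalised to the alpha carbon, would bond to the ortho carbon of a second unit, and the quinone methide would be trapped by the phenol oxygen to give the racemic trans dimer A2.
- Ground for preferring the chosen plan: nothing in the radical coupling controls absolute configuration, so A2 would be racemic and half of it would have to be removed by chiral chromatography. The radical has several coupling sites (alpha–alpha, alpha–O, ring–ring), the resorcinol ring of A1 is itself oxidisable, and the 2'-hydroxychalcone can cyclise. The chosen plan sets C2 with a catalyst and C3 by substrate control.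

Alternative 2:
- Cut: C2–C3.
- Forward key step: intramolecular C–H insertion of the carbene from aryl diazoacetate A3 into the benzylic ether C–H, catalysed by Rh2(R-PTTL)4. This should give the cis ester A4, which would then be epimerised at C3 to reach 7.
- Ground: this is the standard asymmetric answer for this ring system and so fails the first test. It delivers the cis isomer, which requires a base-mediated epimerisation on a compound that can open by beta-elimination. The precursor needs an etherification and a diazo transfer, about four operations to reach 7 against two in the chosen plan. The acetoxy group would deactivate the benzylic C–H toward the electrophilic carbene, whereas in the chosen plan the same group is an asset.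

Alternative 3:
- Cut: C2–C3 and C2–O1, a (4+1) annulation.
- Forward key step: conjugate addition of the sulfonium benzylide A6 to the exocyclic carbon of the acyl ortho-quinone methide A5, then displacement of the sulfide by the phenoxide.
- Ground: A5 is an acyl-substituted quinone methide that is hard to generate cleanly. The betaine would carry a very acidic C–H (alpha to the ketone) beta to the sulfonium, so elimination to a ring-opened 2-hydroxyaryl chalcone competes with ring closure. Absolute control would need a stoichiometric chiral sulfide on a semi-stabilised ylide. The first-formed centre is epimerisable, so only C2 would carry stereochemical information.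

Key step: step 2

Remark: the SMILES is read as the trans-(2S,3S) dihydrobenzofuran with an E enone. In step 1 the (R) ligand is assumed to give the 2S product by analogy with the facial preference of the (S) ligand for cyclic enones. If the assignment at 3 showed the opposite sense, the other ligand antipode would be used and nothing else would change.

## Steps

Step 1
Reactants: 1 6-bromo-4H-chromen-4-one (6-bromochromone); 2 (4-acetoxyphenyl)boronic acid
Product: 3 4-[(2S)-6-bromo-4-oxo-3,4-dihydro-2H-chromen-2-yl]phenyl acetate
Conditions: Pd(OCOCF3)2 (5 mol %), (R)-t-BuPyOx (6 mol %), NH4PF6 (30 mol %), H2O (5 equiv), ClCH2CH2Cl, 60 °C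
Reagents that add atoms: none
Why: Enantioselective conjugate addition of an arylboronic acid to a chromone catalysed by divalent palladium (Hayashi–Miyaura type); the aryl–palladium species adds to C2 on the face left open by the tert-butyl group of the pyridine–oxazoline ligand, which should set C2 as S, and water protonates the palladium enolate. Divalent palladium does not insert into the aryl bromide, and the nearly neutral medium should leave the acetate in place.

Step 2
Reactants: 3 4-[(2S)-6-bromo-4-oxo-3,4-dihydro-2H-chromen-2-yl]phenyl acetate
Product: 7 methyl (2S,3S)-2-(4-acetoxyphenyl)-5-bromo-2,3-dihydro-1-benzofuran-3-carboxylate, via methyl enol ether 4 (not isolated), via C3 aryl-λ3-iodane 5 (not isolated), via trimethyl ortho ester 6 (not isolated)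
Conditions: PhI(OAc)2 (1.2 equiv), conc. H2SO4 (0.3 equiv), HC(OMe)3, 0 °C → rt; then H2O, aq. NaHCO3
Reagents that add atoms: trimethyl orthoformate, COC(OC)OC; water, O
Why: Oxidative ring contraction of a flavanone by trivalent iodine, the cyclic case of the 1,2-aryl shift that turns aryl ketone ketals into arylacetic esters. Acid and HC(OMe)3 convert the ketone into enol ether 4, which attacks PhI(OAc)2 at C3 (chroman numbering) on the face opposite the C2 aryl group while methanol caps C4, giving the trans iodane 5. In the conformer of 5 with the aryl group and the C3–I bond both equatorial, the C3–I bond is antiperiplanar to the ring bond C4–C4a, and the aryl carbon C4a shifts from C4 to C3 through a phenonium bridge as PhI departs, pushed by the two methoxy oxygens on C4; the resulting cation is trapped as ortho ester 6 and hydrolysed to 7 on work-up. The five-membered ring O1–C2–C3–C3a–C7a is therefore closed by a suprafacial 1,2-shift (ring contraction from six to five members), not by a cyclisation, and the old C4 is extruded as the ester carbon. C2 is not touched and keeps the configuration from step 1; C3 is set by substrate control, since anti addition of iodine followed by inversion at C3 places the ester trans to the C2 aryl group, which corresponds to (2S,3S). The step needs migration of C4a in preference to migration of the C2 aryl ring or of O1, to elimination to the flavone and to methanolysis at C3: the ketal oxygens give C4a the push, O1 ortho to C4a stabilises the bridged cation, and the acetoxy group makes the C2 aryl ring a poor migrating group and disfavours ionisation of C2–O1, so that the ee of 3 should be carried over.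

Step 3
Reactants: 7 methyl (2S,3S)-2-(4-acetoxyphenyl)-5-bromo-2,3-dihydro-1-benzofuran-3-carboxylate
Product: 8 (2S,3S)-5-bromo-2-(4-hydroxyphenyl)-N-methoxy-N-methyl-2,3-dihydro-1-benzofuran-3-carboxamide
Conditions: AlMe3 (4 equiv), MeNHOMe·HCl (4 equiv), CH2Cl2, 0 °C → rt; cold 1 M HCl work-up
Reagents that add atoms: N,O-dimethylhydroxylamine hydrochloride, CNOC.Cl
Why: Weinreb amidation of an ester with an aluminium amide; the same reagent, used in excess, should aminolyse the aryl acetate (an activated ester), so the electron-poor mask of step 2 is shed without a separate step. The reagent is Lewis acidic and not basic, so C3 should not be enolised and both stereocentres stay as set.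

Step 4
Reactants: 8 (2S,3S)-5-bromo-2-(4-hydroxyphenyl)-N-methoxy-N-methyl-2,3-dihydro-1-benzofuran-3-carboxamide
Product: 9 (2S,3S)-5-bromo-2-[4-(tert-butyldimethylsilyloxy)phenyl]-N-methoxy-N-methyl-2,3-dihydro-1-benzofuran-3-carboxamide
Conditions: TBSCl (1.3 equiv), imidazole (2.5 equiv), DMF, rt
Reagents that add atoms: tert-butyldimethylsilyl chloride, CC(C)(C)[Si](C)(C)Cl
Why: Standard silylation of a phenol; it masks the acidic O–H before the Grignard step and removes the quinone methide pathway for C2–O1 cleavage until the end.

Step 5
Reactants: 10 4-bromobenzene-1,3-diol (4-bromoresorcinol)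
Product: 11 1-bromo-2,4-bis(tert-butyldimethylsilyloxy)benzene
Conditions: TBSCl (2.4 equiv), imidazole (5 equiv), DMF, rt
Reagents that add atoms: tert-butyldimethylsilyl chloride, CC(C)(C)[Si](C)(C)Cl
Why: Standard double silylation of a resorcinol; the bromine already sits at the carbon that must become the acyl-bearing carbon, so the 2,4-dioxygenation pattern is fixed by the starting material.

Step 6
Reactants: 11 1-bromo-2,4-bis(tert-butyldimethylsilyloxy)benzene
Product: 12 [2,4-bis(tert-butyldimethylsilyloxy)phenyl]magnesium bromide, kept as a titrated THF solution under argon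
Conditions: Mg turnings (2.5 equiv), LiCl (1.25 equiv), THF, rt; decanted from excess Mg and titrated
Reagents that add atoms: magnesium, [Mg]
Why: Grignard formation by direct insertion of magnesium into an aryl bromide, accelerated by LiCl; the reagent is made once as a stock solution and divided between steps 7 and 8. Aryl silyl ethers tolerate an aryl Grignard reagent at room temperature, and the 1,3 shift of silicon from oxygen to carbon that troubles the corresponding aryllithium should be slow for the less polar C–Mg bond.

Step 7
Reactants: 12 [2,4-bis(tert-butyldimethylsilyloxy)phenyl]magnesium bromide; 9 (2S,3S)-5-bromo-2-[4-(tert-butyldimethylsilyloxy)phenyl]-N-methoxy-N-methyl-2,3-dihydro-1-benzofuran-3-carboxamide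
Product: 14 [2,4-bis(tert-butyldimethylsilyloxy)phenyl]{(2S,3S)-5-bromo-2-[4-(tert-butyldimethylsilyloxy)phenyl]-2,3-dihydro-1-benzofuran-3-yl}methanone, via tetrahedral magnesium adduct 13 (not isolated)
Conditions: 12 (2 equiv, THF solution from step 6), 9, THF, 0 °C → rt; aq. NH4Cl
Reagents that add atoms: none
Why: Weinreb ketone synthesis; the chelated adduct 13 does not collapse until work-up, so over-addition is excluded and the acidic ketone C3–H is never exposed to the Grignard reagent. An aryl Grignard reagent does not exchange with the aryl bromide of 9, and any C3 epimer formed would revert to the favoured trans ketone.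

Step 8
Reactants: 12 [2,4-bis(tert-butyldimethylsilyloxy)phenyl]magnesium bromide; 15 prop-2-enal (acrolein)
Product: 16 1-[2,4-bis(tert-butyldimethylsilyloxy)phenyl]prop-2-en-1-ol (racemic)
Conditions: 12 (1 equiv, THF solution from step 6), 15 (1.2 equiv), THF, −78 °C; aq. NH4Cl
Reagents that add atoms: none
Why: 1,2-Addition of an aryl Grignard reagent to an enal, which is favoured over conjugate addition at low temperature without copper; the carbinol stereocentre is removed in step 9.

Step 9
Reactants: 16 1-[2,4-bis(tert-butyldimethylsilyloxy)phenyl]prop-2-en-1-ol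
Product: 17 1-[2,4-bis(tert-butyldimethylsilyloxy)phenyl]prop-2-en-1-one
Conditions: MnO2 (activated, 15 equiv), CH2Cl2, rt
Reagents that add atoms: none
Why: MnO2 oxidation of an alcohol that is both allylic and benzylic; the neutral heterogeneous conditions should spare the silyl ethers, and the vinyl ketone is used at once to avoid polymerisation.

Step 10
Reactants: 14 [2,4-bis(tert-butyldimethylsilyloxy)phenyl]{(2S,3S)-5-bromo-2-[4-(tert-butyldimethylsilyloxy)phenyl]-2,3-dihydro-1-benzofuran-3-yl}methanone; 17 1-[2,4-bis(tert-butyldimethylsilyloxy)phenyl]prop-2-en-1-one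
Product: 18 (2E)-1-[2,4-bis(tert-butyldimethylsilyloxy)phenyl]-3-{(2S,3S)-3-[2,4-bis(tert-butyldimethylsilyloxy)benzoyl]-2-[4-(tert-butyldimethylsilyloxy)phenyl]-2,3-dihydro-1-benzofuran-5-yl}prop-2-en-1-one
Conditions: Pd(P(t-Bu)3)2 (5 mol %), Cy2NMe (1.5 equiv), 17 (2 equiv), BHT (cat.), 1,4-dioxane, 50 °C
Reagents that add atoms: none
Why: Mizoroki–Heck reaction; zerovalent palladium with the bulky electron-rich phosphine inserts into the electron-rich aryl bromide at low temperature, and syn insertion followed by syn beta-hydride elimination gives the E enone. The hindered amine is too weak to open the ring through the C3 enolate, and any C3 epimerisation would only return the favoured trans isomer.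

Step 11
Reactants: 18 (2E)-1-[2,4-bis(tert-butyldimethylsilyloxy)phenyl]-3-{(2S,3S)-3-[2,4-bis(tert-butyldimethylsilyloxy)benzoyl]-2-[4-(tert-butyldimethylsilyloxy)phenyl]-2,3-dihydro-1-benzofuran-5-yl}prop-2-en-1-one
Product: 19 (2E)-3-[(2S,3S)-3-(2,4-dihydroxybenzoyl)-2-(4-hydroxyphenyl)-2,3-dihydro-1-benzofuran-5-yl]-1-(2,4-dihydroxyphenyl)prop-2-en-1-one (target)
Conditions: Bu4NF (7 equiv), AcOH (7 equiv), THF, 0 °C → rt
Reagents that add atoms: none
Why: Fluoride cleavage of aryl silyl ethers; the acetic acid buffer protonates each phenoxide as it forms, which should prevent quinone methide opening of C2–O1, enolisation at C3 and closure of the 2'-hydroxychalcone to a flavanone.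

## Compound list

1 | 6-bromo-4H-chromen-4-one | O=c1ccoc2ccc(Br)cc12 | starting material
2 | (4-acetoxyphenyl)boronic acid | CC(=O)Oc1ccc(B(O)O)cc1 | starting material
3 | 4-[(2S)-6-bromo-4-oxo-3,4-dihydro-2H-chromen-2-yl]phenyl acetate | O=C1C[C@@H](c2ccc(OC(C)=O)cc2)Oc2ccc(Br)cc21 | intermediate
4 | 4-[(2S)-6-bromo-4-methoxy-2H-chromen-2-yl]phenyl acetate | COC1=C[C@@H](c2ccc(OC(C)=O)cc2)Oc2ccc(Br)cc21 | intermediate (not isolated)
5 | 4-{(2R,3R)-3-[acetoxy(phenyl)-λ3-iodanyl]-6-bromo-4,4-dimethoxy-3,4-dihydro-2H-chromen-2-yl}phenyl acetate | COC1(OC)[C@H](I(OC(C)=O)c2ccccc2)[C@@H](c2ccc(OC(C)=O)cc2)Oc2ccc(Br)cc21 | intermediate (not isolated)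
6 | 4-[(2S,3S)-5-bromo-3-(trimethoxymethyl)-2,3-dihydro-1-benzofuran-2-yl]phenyl acetate | Brc1ccc2c(c1)[C@H](C(OC)(OC)OC)[C@@H](c1ccc(OC(C)=O)cc1)O2 | intermediate (not isolated)
7 | methyl (2S,3S)-2-(4-acetoxyphenyl)-5-bromo-2,3-dihydro-1-benzofuran-3-carboxylate | Brc1ccc2c(c1)[C@H](C(=O)OC)[C@@H](c1ccc(OC(C)=O)cc1)O2 | intermediate
8 | (2S,3S)-5-bromo-2-(4-hydroxyphenyl)-N-methoxy-N-methyl-2,3-dihydro-1-benzofuran-3-carboxamide | Brc1ccc2c(c1)[C@H](C(=O)N(C)OC)[C@@H](c1ccc(O)cc1)O2 | intermediate
9 | (2S,3S)-5-bromo-2-[4-(tert-butyldimethylsilyloxy)phenyl]-N-methoxy-N-methyl-2,3-dihydro-1-benzofuran-3-carboxamide | Brc1ccc2c(c1)[C@H](C(=O)N(C)OC)[C@@H](c1ccc(O[Si](C)(C)C(C)(C)C)cc1)O2 | intermediate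
10 | 4-bromobenzene-1,3-diol | Oc1ccc(Br)c(O)c1 | starting material
11 | 1-bromo-2,4-bis(tert-butyldimethylsilyloxy)benzene | CC(C)(C)[Si](C)(C)Oc1ccc(Br)c(O[Si](C)(C)C(C)(C)C)c1 | intermediate
12 | [2,4-bis(tert-butyldimethylsilyloxy)phenyl]magnesium bromide | CC(C)(C)[Si](C)(C)Oc1ccc([Mg]Br)c(O[Si](C)(C)C(C)(C)C)c1 | intermediate (used as a titrated THF solution)
13 | bromomagnesium [2,4-bis(tert-butyldimethylsilyloxy)phenyl]{(2S,3S)-5-bromo-2-[4-(tert-butyldimethylsilyloxy)phenyl]-2,3-dihydro-1-benzofuran-3-yl}[methoxy(methyl)amino]methanolate (carbinol centre undefined) | Brc1ccc2c(c1)[C@H](C(O[Mg]Br)(N(C)OC)c1ccc(O[Si](C)(C)C(C)(C)C)cc1O[Si](C)(C)C(C)(C)C)[C@@H](c1ccc(O[Si](C)(C)C(C)(C)C)cc1)O2 | intermediate (not isolated)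
14 | [2,4-bis(tert-butyldimethylsilyloxy)phenyl]{(2S,3S)-5-bromo-2-[4-(tert-butyldimethylsilyloxy)phenyl]-2,3-dihydro-1-benzofuran-3-yl}methanone | Brc1ccc2c(c1)[C@H](C(=O)c1ccc(O[Si](C)(C)C(C)(C)C)cc1O[Si](C)(C)C(C)(C)C)[C@@H](c1ccc(O[Si](C)(C)C(C)(C)C)cc1)O2 | intermediate
15 | prop-2-enal | C=CC=O | starting material
16 | 1-[2,4-bis(tert-butyldimethylsilyloxy)phenyl]prop-2-en-1-ol (racemic) | C=CC(O)c1ccc(O[Si](C)(C)C(C)(C)C)cc1O[Si](C)(C)C(C)(C)C | intermediate
17 | 1-[2,4-bis(tert-butyldimethylsilyloxy)phenyl]prop-2-en-1-one | C=CC(=O)c1ccc(O[Si](C)(C)C(C)(C)C)cc1O[Si](C)(C)C(C)(C)C | intermediate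
18 | (2E)-1-[2,4-bis(tert-butyldimethylsilyloxy)phenyl]-3-{(2S,3S)-3-[2,4-bis(tert-butyldimethylsilyloxy)benzoyl]-2-[4-(tert-butyldimethylsilyloxy)phenyl]-2,3-dihydro-1-benzofuran-5-yl}prop-2-en-1-one | O=C(/C=C/c1ccc2c(c1)[C@H](C(=O)c1ccc(O[Si](C)(C)C(C)(C)C)cc1O[Si](C)(C)C(C)(C)C)[C@@H](c1ccc(O[Si](C)(C)C(C)(C)C)cc1)O2)c1ccc(O[Si](C)(C)C(C)(C)C)cc1O[Si](C)(C)C(C)(C)C | intermediate
19 | (2E)-3-[(2S,3S)-3-(2,4-dihydroxybenzoyl)-2-(4-hydroxyphenyl)-2,3-dihydro-1-benzofuran-5-yl]-1-(2,4-dihydroxyphenyl)prop-2-en-1-one | O=C(/C=C/c1ccc2c(c1)[C@H](C(=O)c1ccc(O)cc1O)[C@@H](c1ccc(O)cc1)O2)c1ccc(O)cc1O | target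

## Step count and least certain steps

Total step count: 11. Longest linear sequence: 7 steps (steps 1, 2, 3, 4, 7, 10 and 11); steps 5, 6, 8 and 9 form the side branch.

**Step 2 (key step).** The most likely failure is diversion of iodane 5 before the ring bond migrates. The exits are a 1,2-shift of the C2 aryl ring from the diaxial conformer, elimination to the flavone if ketalisation lags behind oxidation, and methanolysis at C3. Acid-promoted ionisation of C2–O1 could also erode the ee. All of these are low-barrier paths from one hypernucleofugal intermediate, and only the conformer with an equatorial C–I bond leads to contraction.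
Fallback: the fallback sets out from 3 and separates installation of the leaving group from the migration, with no oxidant present at the migration stage. Bromination of 3 with PhNMe3Br3 in THF should give the trans bromo ketone 4-[(2R,3R)-3,6-dibromo-4-oxo-3,4-dihydro-2H-chromen-2-yl]phenyl acetate F1, whose relative configuration can be secured by crystallisation. Ketalisation with HC(OMe)3 and catalytic TsOH would give the bromo ketal 4-[(2R,3R)-3,6-dibromo-4,4-dimethoxy-3,4-dihydro-2H-chromen-2-yl]phenyl acetate F2. AgBF4 in HC(OMe)3/MeOH would then trigger the known silver-assisted 1,2-aryl shift of an alpha-halo ketal, with the same antiperiplanar ring bond, to ortho ester 6. Hydrolysis brings the route back at 7.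

**Step 1.** The likely problems are incomplete enantioface discrimination on the 6-bromo substrate and partial hydrolysis of the acetate in the wet medium, which would give a phenol that racemises and cannot enter step 2.
Fallback: the fallback sets out from 1 and 2 and replaces asymmetric catalysis by resolution. Conjugate addition with Pd(OCOCF3)2 and 2,2'-bipyridine would give the racemic flavanone rac-4-(6-bromo-4-oxo-3,4-dihydro-2H-chromen-2-yl)phenyl acetate F3. Kinetic resolution by asymmetric transfer hydrogenation (RuCl(p-cymene)[TsDPEN], HCO2H/Et3N), using the catalyst antipode that reduces the 2R ketone, would convert that enantiomer into the cis alcohol 4-[(2R,4R)-6-bromo-4-hydroxy-3,4-dihydro-2H-chromen-2-yl]phenyl acetate F4. The unreduced 2S ketone would be separated, and the route resumes at 3.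

**Step 7.** The hindered ortho-silyloxy aryl Grignard reagent may deprotonate C3–H of 9 (benzylic and alpha to the amide) or fail to add to the branched amide, returning starting material.
Fallback: the fallback sets out from 9 and uses a more electrophilic carbonyl. Reduction with i-Bu2AlH at −78 °C would give the aldehyde (2S,3S)-5-bromo-2-[4-(tert-butyldimethylsilyloxy)phenyl]-2,3-dihydro-1-benzofuran-3-carbaldehyde F5. Addition of 12 at −78 °C would give the carbinol [2,4-bis(tert-butyldimethylsilyloxy)phenyl]{(2S,3R)-5-bromo-2-[4-(tert-butyldimethylsilyloxy)phenyl]-2,3-dihydro-1-benzofuran-3-yl}methanol F6 as a mixture of carbinol epimers. Oxidation with Dess–Martin periodinane returns to the route at 14.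

**Step 10.** The likely problems are polymerisation of 17, slow oxidative addition to the electron-rich bromide, and amine-mediated loss of integrity at C3 or opening of C2–O1 on prolonged heating.
Fallback: the fallback sets out from 14 and is base-free. Stille coupling with tributyl(vinyl)stannane (Pd(PPh3)4, toluene, 90 °C) would give the styrene [2,4-bis(tert-butyldimethylsilyloxy)phenyl]{(2S,3S)-2-[4-(tert-butyldimethylsilyloxy)phenyl]-5-vinyl-2,3-dihydro-1-benzofuran-3-yl}methanone F7. Cross-metathesis of F7 with 17 (second-generation Hoveyda–Grubbs catalyst, CH2Cl2, 40 °C) should give the E enone and returns to the route at 18.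

## Further compounds

F1 | step 2 | 4-[(2R,3R)-3,6-dibromo-4-oxo-3,4-dihydro-2H-chromen-2-yl]phenyl acetate | O=C1[C@H](Br)[C@@H](c2ccc(OC(C)=O)cc2)Oc2ccc(Br)cc21
F2 | step 2 | 4-[(2R,3R)-3,6-dibromo-4,4-dimethoxy-3,4-dihydro-2H-chromen-2-yl]phenyl acetate | COC1(OC)[C@H](Br)[C@@H](c2ccc(OC(C)=O)cc2)Oc2ccc(Br)cc21
F3 | step 1 | rac-4-(6-bromo-4-oxo-3,4-dihydro-2H-chromen-2-yl)phenyl acetate | O=C1CC(c2ccc(OC(C)=O)cc2)Oc2ccc(Br)cc21
F4 | step 1 | 4-[(2R,4R)-6-bromo-4-hydroxy-3,4-dihydro-2H-chromen-2-yl]phenyl acetate | O[C@@H]1C[C@H](c2ccc(OC(C)=O)cc2)Oc2ccc(Br)cc21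
F5 | step 7 | (2S,3S)-5-bromo-2-[4-(tert-butyldimethylsilyloxy)phenyl]-2,3-dihydro-1-benzofuran-3-carbaldehyde | Brc1ccc2c(c1)[C@H](C=O)[C@@H](c1ccc(O[Si](C)(C)C(C)(C)C)cc1)O2
F6 | step 7 | [2,4-bis(tert-butyldimethylsilyloxy)phenyl]{(2S,3R)-5-bromo-2-[4-(tert-butyldimethylsilyloxy)phenyl]-2,3-dihydro-1-benzofuran-3-yl}methanol (carbinol centre undefined) | Brc1ccc2c(c1)[C@H](C(O)c1ccc(O[Si](C)(C)C(C)(C)C)cc1O[Si](C)(C)C(C)(C)C)[C@@H](c1ccc(O[Si](C)(C)C(C)(C)C)cc1)O2
F7 | step 10 | [2,4-bis(tert-butyldimethylsilyloxy)phenyl]{(2S,3S)-2-[4-(tert-butyldimethylsilyloxy)phenyl]-5-vinyl-2,3-dihydro-1-benzofuran-3-yl}methanone | C=Cc1ccc2c(c1)[C@H](C(=O)c1ccc(O[Si](C)(C)C(C)(C)C)cc1O[Si](C)(C)C(C)(C)C)[C@@H](c1ccc(O[Si](C)(C)C(C)(C)C)cc1)O2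
A1 | alternative 1 | isoliquiritigenin, (2E)-1-(2,4-dihydroxyphenyl)-3-(4-hydroxyphenyl)prop-2-en-1-one | O=C(/C=C/c1ccc(O)cc1)c1ccc(O)cc1O
A2 | alternative 1 | racemic trans dimer, (2RS,3RS) form of 19 (one enantiomer drawn) | O=C(/C=C/c1ccc2c(c1)[C@H](C(=O)c1ccc(O)cc1O)[C@@H](c1ccc(O)cc1)O2)c1ccc(O)cc1O
A3 | alternative 2 | methyl 2-{2-[(4-acetoxybenzyl)oxy]-5-bromophenyl}-2-diazoacetate | COC(=O)C(=[N+]=[N-])c1cc(Br)ccc1OCc1ccc(OC(C)=O)cc1
A4 | alternative 2 | methyl (2S,3R)-2-(4-acetoxyphenyl)-5-bromo-2,3-dihydro-1-benzofuran-3-carboxylate (cis) | Brc1ccc2c(c1)[C@@H](C(=O)OC)[C@@H](c1ccc(OC(C)=O)cc1)O2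
A5 | alternative 3 | 4-bromo-6-{2-[2,4-bis(tert-butyldimethylsilyloxy)phenyl]-2-oxoethylidene}cyclohexa-2,4-dien-1-one (formed in situ, double-bond geometry not fixed) | O=C1C=CC(Br)=CC1=CC(=O)c1ccc(O[Si](C)(C)C(C)(C)C)cc1O[Si](C)(C)C(C)(C)C
A6 | alternative 3 | dimethylsulfonium [4-(tert-butyldimethylsilyloxy)phenyl]methanide | C[S+](C)[CH-]c1ccc(O[Si](C)(C)C(C)(C)C)cc1
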